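**Retrosynthetic overview**

1. Target ⇐ substrate-controlled hydride reduction of the C4 ketone of the free (2R,3R)-dihydroflavonol (last step; C4 is set by C2 and C3).
2. Free dihydroflavonol ⇐ hydrogenolysis of its pentabenzyl ether.
3. Ring C (the only ring made; rings A and B are bought as arenes) ⇐ O1–C2 ring closure plus C3–OH installation in one catalytic asymmetric oxa-Michael/enolate-hydroxylation cascade on a 2'-hydroxychalcone (sets C2 and C3).
4. Chalcone ⇐ Claisen–Schmidt condensation of a symmetrically substituted 2-hydroxyacetophenone with 3,4,5-tris(benzyloxy)benzaldehyde.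
5. Ring A oxygenation ⇐ two aryl C–OMe bonds by dibromination/copper methoxylation of 2,4,6-trihydroxyacetophenone, then selective dibenzylation.

Assumption: 3,4,5-tris(benzyloxy)benzaldehyde is bought as a catalogue compound; flavonoid numbering (O1, C2, C3, C4; rings A, B, C) is used throughout.

**Route**

Step 1
Reactants: 1 2,4,6-trihydroxyacetophenone
Product: 2 1-(3,5-dibromo-2,4,6-trihydroxyphenyl)ethan-1-one
Conditions: Br2 (2.05 equiv), AcOH, 15 °C to rt
Reagents that add atoms: bromine, BrBr
Why: Electrophilic aromatic bromination; the two free positions of the phloroglucinol ring are by far the most nucleophilic sites and both are substituted by two equivalents of bromine, while the acetyl group is untouched.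

Step 2
Reactants: 2 1-(3,5-dibromo-2,4,6-trihydroxyphenyl)ethan-1-one
Product: 3 1-(2,4,6-trihydroxy-3,5-dimethoxyphenyl)ethan-1-one
Conditions: NaOMe (10 equiv, 30% in MeOH), CuBr (0.5 equiv), DMF, 110 °C, Ar; acidic work-up
Reagents that add atoms: sodium methoxide, [Na+].[O-]C
Why: Ullmann-type copper-mediated methoxylation (aryl C–O coupling) of a bromophenoxide, the transformation that converts ortho-bromophenols such as 5-bromovanillin or 6,8-dibromo-5,7-dihydroxyflavones into their methyl ethers; free phenoxides are tolerated and the ring symmetry removes any regiochemical question.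

Step 3
Reactants: 3 1-(2,4,6-trihydroxy-3,5-dimethoxyphenyl)ethan-1-one
Product: 4 1-[4,6-bis(benzyloxy)-2-hydroxy-3,5-dimethoxyphenyl]ethan-1-one
Conditions: BnBr (2.1 equiv), K2CO3 (2.5 equiv), DMF, rt, N2
Reagents that add atoms: benzyl bromide, BrCc1ccccc1
Why: Williamson etherification under weak base; the para hydroxyl (most acidic, not hydrogen-bonded) and then one ortho hydroxyl react, the last ortho hydroxyl stays free because it is locked in a hydrogen bond to the acetyl carbonyl, C-benzylation is impossible on the fully substituted ring, and the two ortho hydroxyls are equivalent by symmetry.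

Step 4
Reactants: 4 1-[4,6-bis(benzyloxy)-2-hydroxy-3,5-dimethoxyphenyl]ethan-1-one; 5 3,4,5-tris(benzyloxy)benzaldehyde
Product: 7 (E)-1-[4,6-bis(benzyloxy)-2-hydroxy-3,5-dimethoxyphenyl]-3-[3,4,5-tris(benzyloxy)phenyl]prop-2-en-1-one, via aldol adduct 6 (not isolated)
Conditions: KOH (50% aq., 10 equiv), EtOH–THF, rt, 36 h; cold neutralisation
Reagents that add atoms: none
Why: Claisen–Schmidt (crossed aldol) condensation of the methyl ketone enolate with the non-enolisable aldehyde, with E1cB dehydration of aldol 6 to the conjugated E-enone, whose potassium phenoxide stays open-chain in base.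

Step 5
Reactants: 7 (E)-1-[4,6-bis(benzyloxy)-2-hydroxy-3,5-dimethoxyphenyl]-3-[3,4,5-tris(benzyloxy)phenyl]prop-2-en-1-one
Product: 9 (2R,3R)-5,7-bis(benzyloxy)-3-hydroxy-6,8-dimethoxy-2-[3,4,5-tris(benzyloxy)phenyl]-2,3-dihydro-4H-chromen-4-one, via flavanone enolate 8 (not isolated)
Conditions: 3-phenyl-2-(phenylsulfonyl)oxaziridine (1.15 equiv, slow addition), N-(9-anthracenylmethyl)hydroquinidinium or N-(9-anthracenylmethyl)hydroquininium bromide (10 mol%; the pseudo-enantiomer that gives (2R,3R)-9), Cs2CO3 (1.2 equiv), toluene–CH2Cl2 (9:1), 4 Å MS, −20 °C; pH 7 buffer quench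
Reagents that add atoms: 3-phenyl-2-(phenylsulfonyl)oxaziridine, O=S(=O)(N1OC1c1ccccc1)c1ccccc1
Why: Proposed new method: a phase-transfer-catalysed oxa-Michael/enolate-oxygenation cascade that closes ring C (O1–C2) and installs the 3-OH (C3–O) in one operation; the phenoxide of 7 cyclises reversibly (6-endo oxa-Michael, favoured by the 6'-benzyloxy group) to flavanone enolate 8, whose two C2 antipodes interconvert through the achiral open phenoxide, and the chiral ammonium ion pair (9-OH hydrogen bond to the enolate oxygen, anthracenyl group shielding one face) is meant to let the (2S)-enolate be oxidised faster by the N-sulfonyloxaziridine (Curtin–Hammett control of C2), oxygen arriving at C3 anti to the C2 aryl group to give the 2,3-trans (2R,3R) ketol, while the aprotic medium and low temperature keep enolate trapping ahead of protonation and over-oxidation and hydrogencarbonate protonates the product alkoxide to regenerate the carbonate; the closest known reaction types are the bifunctional-catalyst asymmetric oxa-Michael cyclisation of 2'-hydroxychalcones to flavanones, its tandem variant with electrophilic fluorination of activated chalcones, and the Davis oxaziridine hydroxylation of ketone enolates; the sense of induction cannot be predicted for a new reaction, so it is checked on the first run and whichever salt delivers the drawn enantiomer is used.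

Step 6
Reactants: 9 (2R,3R)-5,7-bis(benzyloxy)-3-hydroxy-6,8-dimethoxy-2-[3,4,5-tris(benzyloxy)phenyl]-2,3-dihydro-4H-chromen-4-one
Product: 10 (2R,3R)-3,5,7-trihydroxy-6,8-dimethoxy-2-(3,4,5-trihydroxyphenyl)-2,3-dihydro-4H-chromen-4-one
Conditions: H2 (1 atm), 10% Pd/C, EtOAc–MeOH (1:1), rt
Reagents that add atoms: none
Why: Catalytic hydrogenolysis of the five benzyl ethers; the hydrogen-bonded aryl ketone, the two methyl ethers and the secondary C2–O1 ring bond survive at one atmosphere and room temperature, and the neutral conditions do not epimerise C2 or C3.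

Step 7
Reactants: 10 (2R,3R)-3,5,7-trihydroxy-6,8-dimethoxy-2-(3,4,5-trihydroxyphenyl)-2,3-dihydro-4H-chromen-4-one
Product: 11 (2R,3S,4R)-6,8-dimethoxy-2-(3,4,5-trihydroxyphenyl)-3,4-dihydro-2H-chromene-3,4,5,7-tetrol
Conditions: NaBH4 (5 equiv), EtOH, 0 °C, Ar; cold pH 6.5 buffer work-up, Sephadex LH-20
Reagents that add atoms: none
Why: Substrate-controlled borohydride reduction; hydride adds axially to the C4 carbonyl of the half-chair carrying the C2 aryl and C3 hydroxyl groups equatorial, giving the equatorial 4-OH trans to the 3-OH (4R), the same 2,3-trans-3,4-trans outcome known for dihydroquercetin and dihydromyricetin, and the cold near-neutral work-up avoids ionisation at C4.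

**Compound list**

1 | 2,4,6-trihydroxyacetophenone | CC(=O)c1c(O)cc(O)cc1O | starting material
2 | 1-(3,5-dibromo-2,4,6-trihydroxyphenyl)ethan-1-one | CC(=O)c1c(O)c(Br)c(O)c(Br)c1O | intermediate
3 | 1-(2,4,6-trihydroxy-3,5-dimethoxyphenyl)ethan-1-one | CC(=O)c1c(O)c(OC)c(O)c(OC)c1O | intermediate
4 | 1-[4,6-bis(benzyloxy)-2-hydroxy-3,5-dimethoxyphenyl]ethan-1-one | CC(=O)c1c(O)c(OC)c(OCc2ccccc2)c(OC)c1OCc2ccccc2 | intermediate
5 | 3,4,5-tris(benzyloxy)benzaldehyde | O=Cc1cc(OCc2ccccc2)c(OCc2ccccc2)c(OCc2ccccc2)c1 | starting material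
6 | 1-[4,6-bis(benzyloxy)-2-hydroxy-3,5-dimethoxyphenyl]-3-hydroxy-3-[3,4,5-tris(benzyloxy)phenyl]propan-1-one (racemic aldol adduct, not isolated) | O=C(CC(O)c1cc(OCc2ccccc2)c(OCc2ccccc2)c(OCc2ccccc2)c1)c1c(O)c(OC)c(OCc2ccccc2)c(OC)c1OCc2ccccc2 | intermediate
7 | (E)-1-[4,6-bis(benzyloxy)-2-hydroxy-3,5-dimethoxyphenyl]-3-[3,4,5-tris(benzyloxy)phenyl]prop-2-en-1-one | O=C(/C=C/c1cc(OCc2ccccc2)c(OCc2ccccc2)c(OCc2ccccc2)c1)c1c(O)c(OC)c(OCc2ccccc2)c(OC)c1OCc2ccccc2 | intermediate
8 | (2S)-5,7-bis(benzyloxy)-6,8-dimethoxy-2-[3,4,5-tris(benzyloxy)phenyl]-2H-chromen-4-olate (flavanone enolate, ammonium ion pair, not isolated) | COc1c(OCc3ccccc3)c(OC)c2c(c1OCc3ccccc3)C([O-])=C[C@@H](c1cc(OCc3ccccc3)c(OCc3ccccc3)c(OCc3ccccc3)c1)O2 | intermediate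
9 | (2R,3R)-5,7-bis(benzyloxy)-3-hydroxy-6,8-dimethoxy-2-[3,4,5-tris(benzyloxy)phenyl]-2,3-dihydro-4H-chromen-4-one | COc1c(OCc3ccccc3)c(OC)c2c(c1OCc3ccccc3)C(=O)[C@H](O)[C@@H](c1cc(OCc3ccccc3)c(OCc3ccccc3)c(OCc3ccccc3)c1)O2 | intermediate
10 | (2R,3R)-3,5,7-trihydroxy-6,8-dimethoxy-2-(3,4,5-trihydroxyphenyl)-2,3-dihydro-4H-chromen-4-one | COc1c(O)c(OC)c2c(c1O)C(=O)[C@H](O)[C@@H](c1cc(O)c(O)c(O)c1)O2 | intermediate
11 | (2R,3S,4R)-6,8-dimethoxy-2-(3,4,5-trihydroxyphenyl)-3,4-dihydro-2H-chromene-3,4,5,7-tetrol | COc1c(O)c(OC)c2c(c1O)[C@@H](O)[C@H](O)[C@@H](c1cc(O)c(O)c(O)c1)O2 | target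

**Totals and risks**

Total step count: 7. Longest linear sequence: 7 steps (1 → 11); aldehyde 5 enters at step 4.

The three steps most likely to fail:

Step 5 (the new cascade). Risks are low enantioselectivity, enolate protonation outrunning oxygenation, and over-oxidation of the ketol towards the flavonol. A partly enantioenriched 9 can be upgraded by recrystallisation. The fallback uses known chemistry, sets out from 7 and comes back at 9. O-Methoxymethylation of the 2'-hydroxyl (NaH, MOMCl, THF, 0 °C) gives (E)-1-[4,6-bis(benzyloxy)-3,5-dimethoxy-2-(methoxymethoxy)phenyl]-3-[3,4,5-tris(benzyloxy)phenyl]prop-2-en-1-one F1. Juliá–Colonna epoxidation (poly-L-leucine, urea–H2O2, DBU, THF) gives the trans epoxy ketone [4,6-bis(benzyloxy)-3,5-dimethoxy-2-(methoxymethoxy)phenyl]{(2R,3S)-3-[3,4,5-tris(benzyloxy)phenyl]oxiran-2-yl}methanone F2. HCl in MeOH–THF at 50 °C then removes the MOM group, and the freed phenol opens the epoxide 6-endo at the benzylic carbon with inversion, which gives 9.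

Step 2 (copper methoxylation of the free dibromotriol). Risks are hydrodebromination and air oxidation of the very electron-rich product. The fallback sets out from 2 and comes back at 4, bypassing 3. Perbenzylation (BnBr, K2CO3, DMF, 60 °C) gives 1-[2,4,6-tris(benzyloxy)-3,5-dibromophenyl]ethan-1-one F3. Palladium-catalysed C–O cross-coupling with methanol on this neutral dibromide (Pd2(dba)3, tBuBrettPhos, Cs2CO3, MeOH–toluene, 80 °C) gives 1-[2,4,6-tris(benzyloxy)-3,5-dimethoxyphenyl]ethan-1-one F4. BCl3 (1.05 equiv, CH2Cl2, −78 °C) then cleaves only one benzyl ether ortho to the carbonyl by chelation (the two ortho ethers are equivalent), which gives 4.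

Step 7 (reduction of the free polyphenol). Risks are incomplete 3,4-trans selectivity and loss of the acid- and air-sensitive flavan-3,4-diol on isolation. The fallback sets out from 9 and comes back at 11, bypassing 10. NaBH4 in THF–MeOH at 0 °C on the benzyl-protected ketone gives (2R,3S,4R)-5,7-bis(benzyloxy)-6,8-dimethoxy-2-[3,4,5-tris(benzyloxy)phenyl]-3,4-dihydro-2H-chromene-3,4-diol F5, a stable compound that can be chromatographed free of the minor 3,4-cis isomer. Hydrogenolysis (H2, Pd(OH)2/C, EtOAc–MeOH, a little NaHCO3 to suppress C4–O cleavage) then gives 11 after simple filtration.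

**Further compounds**

F1 | step 5 | (E)-1-[4,6-bis(benzyloxy)-3,5-dimethoxy-2-(methoxymethoxy)phenyl]-3-[3,4,5-tris(benzyloxy)phenyl]prop-2-en-1-one | O=C(/C=C/c1cc(OCc2ccccc2)c(OCc2ccccc2)c(OCc2ccccc2)c1)c1c(OCOC)c(OC)c(OCc2ccccc2)c(OC)c1OCc2ccccc2
F2 | step 5 | [4,6-bis(benzyloxy)-3,5-dimethoxy-2-(methoxymethoxy)phenyl]{(2R,3S)-3-[3,4,5-tris(benzyloxy)phenyl]oxiran-2-yl}methanone | O=C([C@@H]1O[C@H]1c3cc(OCc2ccccc2)c(OCc2ccccc2)c(OCc2ccccc2)c3)c1c(OCOC)c(OC)c(OCc2ccccc2)c(OC)c1OCc2ccccc2
F3 | step 2 | 1-[2,4,6-tris(benzyloxy)-3,5-dibromophenyl]ethan-1-one | CC(=O)c1c(OCc2ccccc2)c(Br)c(OCc2ccccc2)c(Br)c1OCc2ccccc2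
F4 | step 2 | 1-[2,4,6-tris(benzyloxy)-3,5-dimethoxyphenyl]ethan-1-one | CC(=O)c1c(OCc2ccccc2)c(OC)c(OCc2ccccc2)c(OC)c1OCc2ccccc2
F5 | step 7 | (2R,3S,4R)-5,7-bis(benzyloxy)-6,8-dimethoxy-2-[3,4,5-tris(benzyloxy)phenyl]-3,4-dihydro-2H-chromene-3,4-diol | COc1c(OCc3ccccc3)c(OC)c2c(c1OCc3ccccc3)[C@@H](O)[C@H](O)[C@@H](c1cc(OCc3ccccc3)c(OCc3ccccc3)c(OCc3ccccc3)c1)O2
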